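**Plan**
1. Retrosynthesis first removes the two aryl tert-butyl ethers and the acetate C–O bond, then cuts the ring bond C2–C3 of the quinone (numbered C1(=O), C2(OAc), C3(Ar), C4(=O), C5(H), C6(Ar)), giving an acyclic keto ester.
2. The enabling feature is the C4(=O)–C5H=C6(Ar)–C1(=O) cis-enedione that remains: it is a 3-aryl-2,5-disubstituted furan whose ring oxygen bridges C1 and C4, with C2 as the ester carbon on one α-position and C3 as the benzylic CH2 on the other.
3. The furan is cut at the C6–aryl and C3–aryl bonds (one boronic acid, used twice) and at the C3–C4 bond (chloromethylation of methyl 3-bromo-2-furoate).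
4. Forward order: chloromethylation, twofold Suzuki coupling, singlet-oxygen opening of the furan, Dieckmann closure of the only carbocycle as the 2-hydroxyquinone, O-acetylation, acidolysis of the tert-butyl ethers.
5. Stereochemistry: the target has no stereocentre; the one geometric requirement, the Z-enedione needed for ring closure, is inherited from the furan ring.

Key step: step 4

Remark: the target is achiral (no stereocentre, no stereogenic double bond), so it is made as drawn; paraformaldehyde is listed as its monomer, and the two bicyclic intermediates are racemic with one enantiomer drawn.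

**Step 1**
Reactants: 1 methyl 3-bromofuran-2-carboxylate; 2 formaldehyde (used as paraformaldehyde)
Product: 4 methyl 3-bromo-5-(chloromethyl)furan-2-carboxylate, via hydroxymethyl bromofuroate 3 (not isolated)
Conditions: (CH2O)n, HCl (g), ZnCl2 (cat.), CHCl3, 25 → 45 °C
Reagents that add atoms: hydrogen chloride, Cl
Why: Blanc chloromethylation, which is established for 2-furoate esters at the free α-position C5; the furfuryl alcohol 3 formed first is converted to the chloride by HCl/ZnCl2, and the anhydrous acid should leave the ester and the C–Br bond alone.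

**Step 2**
Reactants: 4 methyl 3-bromo-5-(chloromethyl)furan-2-carboxylate; 5 4-(tert-butoxy)phenylboronic acid (2.4 equiv)
Product: 8 methyl 5-[4-(tert-butoxy)benzyl]-3-[4-(tert-butoxy)phenyl]furan-2-carboxylate, via bromo benzylfuroate 6 (not isolated), via chloromethyl arylfuroate 7 (not isolated)
Conditions: Pd(PPh3)4 (5 mol %), Na2CO3, DME/H2O 5:1, 80 °C
Reagents that add atoms: none
Why: Twofold Suzuki–Miyaura coupling, in which both the C3–Br bond (activated by the neighbouring ester) and the furfuryl C–Cl bond add oxidatively to Pd(0), so one boronic acid supplies both aryl groups and either mono-coupled ester (6 or 7) converges on 8.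

**Step 3**
Reactants: 8 methyl 5-[4-(tert-butoxy)benzyl]-3-[4-(tert-butoxy)phenyl]furan-2-carboxylate
Product: 10 methyl (Z)-3,6-bis[4-(tert-butoxy)phenyl]-2,5-dioxohex-3-enoate, via furan endoperoxide 9 (not isolated)
Conditions: O2, hν (white LED), tetraphenylporphyrin (cat.), CH2Cl2, −30 °C; then Me2S, −30 → 0 °C; used directly
Reagents that add atoms: dioxygen, O=O
Why: Singlet-oxygen [4+2] cycloaddition across the furan 2,5-positions followed by sulfide reduction of the endoperoxide is a known way from furoate esters to cis-diacylethylenes; the Z geometry is fixed by the ring, and the aryl ethers and ester should be inert to 1O2 and Me2S.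

**Step 4**
Reactants: 10 methyl (Z)-3,6-bis[4-(tert-butoxy)phenyl]-2,5-dioxohex-3-enoate
Product: 12 2-hydroxy-3,6-bis[4-(tert-butoxy)phenyl]cyclohexa-2,5-diene-1,4-dione, via sodium hydroxyquinonate 11 (not isolated)
Conditions: NaOMe (2.2 equiv), MeOH/THF 1:1, 0 °C → rt; then 1 M HCl, 0 °C
Reagents that add atoms: none
Why: Methoxide deprotonates the benzylic C3 methylene next to the C4 ketone, the enolate carbon adds to the ester carbonyl C2, methoxide leaves, and the resulting cyclohex-5-ene-1,2,4-trione is deprotonated to the vinylogous carboxylate 11, which acid should release as hydroxyquinone 12 with no redox adjustment. The closest known reaction type is the Dieckmann/Claisen condensation of a ketone enolate with an oxalyl (α-keto) ester, which gives cyclic 1,2,4-triones from ketones and dialkyl oxalates and hydroxyquinones from arylpyruvate esters. The ring closes in a 6-(enolexo)-exo-trig mode, possible because the Z double bond inherited from the furan holds C1 and C4 on the same side; no stereocentre is created. The selectivity needed is acylation at C2 over 5-(enolexo)-exo-trig aldol addition to the more electrophilic C1 ketone: the aldol adduct cannot dehydrate without becoming a cyclopentadienone, so it should revert under the equilibrating methoxide/methanol conditions, whereas loss of methoxide and formation of the stabilised anion 11 is irreversible. Methoxide matches the methyl ester, so no ester scrambling arises, and its reversible conjugate addition lets any E isomer return to the Z form that cyclises.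

**Step 5**
Reactants: 12 2-hydroxy-3,6-bis[4-(tert-butoxy)phenyl]cyclohexa-2,5-diene-1,4-dione
Product: 13 2,5-bis[4-(tert-butoxy)phenyl]-3,6-dioxocyclohexa-1,4-dien-1-yl acetate
Conditions: Ac2O (3 equiv), Et3N (1.5 equiv), CH2Cl2, 0 °C; cold dilute-acid wash
Reagents that add atoms: acetic anhydride, CC(=O)OC(C)=O
Why: O-Acylation of the strongly acidic vinylogous carboxylic acid, the only free OH, as its ammonium salt with excess anhydride is the standard esterification of 2-hydroxy-1,4-quinones; the tert-butyl ethers are inert.

**Step 6**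
Reactants: 13 2,5-bis[4-(tert-butoxy)phenyl]-3,6-dioxocyclohexa-1,4-dien-1-yl acetate
Product: 14 neonambiquinone A, 2,5-bis(4-hydroxyphenyl)-3,6-dioxocyclohexa-1,4-dien-1-yl acetate
Conditions: TFA/CH2Cl2 1:3, 0 °C → rt, N2 sweep
Reagents that add atoms: none
Why: Acidolysis of aryl tert-butyl ethers (E1 loss of 2-methylpropene) in TFA is neither nucleophilic nor reducing, so the quinone and its vinylogous-anhydride acetate should survive and the only by-product is a volatile alkene.

**Compound list**
1 | methyl 3-bromofuran-2-carboxylate | COC(=O)c1occc1Br | starting material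
2 | formaldehyde (used as paraformaldehyde) | C=O | starting material
3 | methyl 3-bromo-5-(hydroxymethyl)furan-2-carboxylate | COC(=O)c1oc(CO)cc1Br | intermediate
4 | methyl 3-bromo-5-(chloromethyl)furan-2-carboxylate | COC(=O)c1oc(CCl)cc1Br | intermediate
5 | 4-(tert-butoxy)phenylboronic acid | CC(C)(C)Oc1ccc(B(O)O)cc1 | starting material
6 | methyl 3-bromo-5-[4-(tert-butoxy)benzyl]furan-2-carboxylate | COC(=O)c1oc(Cc2ccc(OC(C)(C)C)cc2)cc1Br | intermediate
7 | methyl 3-[4-(tert-butoxy)phenyl]-5-(chloromethyl)furan-2-carboxylate | COC(=O)c1oc(CCl)cc1-c1ccc(OC(C)(C)C)cc1 | intermediate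
8 | methyl 5-[4-(tert-butoxy)benzyl]-3-[4-(tert-butoxy)phenyl]furan-2-carboxylate | COC(=O)c1oc(Cc2ccc(OC(C)(C)C)cc2)cc1-c1ccc(OC(C)(C)C)cc1 | intermediate
9 | methyl 4-[4-(tert-butoxy)benzyl]-6-[4-(tert-butoxy)phenyl]-2,3,7-trioxabicyclo[2.2.1]hept-5-ene-1-carboxylate (racemic) | COC(=O)[C@]12OO[C@](Cc3ccc(OC(C)(C)C)cc3)(O1)C=C2c1ccc(OC(C)(C)C)cc1 | intermediate
10 | methyl (Z)-3,6-bis[4-(tert-butoxy)phenyl]-2,5-dioxohex-3-enoate | COC(=O)C(=O)/C(c1ccc(OC(C)(C)C)cc1)=C\C(=O)Cc1ccc(OC(C)(C)C)cc1 | intermediate
11 | sodium 2,5-bis[4-(tert-butoxy)phenyl]-3,6-dioxocyclohexa-1,4-dien-1-olate | [Na+].[O-]C1=C(c2ccc(OC(C)(C)C)cc2)C(=O)C=C(c2ccc(OC(C)(C)C)cc2)C1=O | intermediate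
12 | 2-hydroxy-3,6-bis[4-(tert-butoxy)phenyl]cyclohexa-2,5-diene-1,4-dione | OC1=C(c2ccc(OC(C)(C)C)cc2)C(=O)C=C(c2ccc(OC(C)(C)C)cc2)C1=O | intermediate
13 | 2,5-bis[4-(tert-butoxy)phenyl]-3,6-dioxocyclohexa-1,4-dien-1-yl acetate | CC(=O)OC1=C(c2ccc(OC(C)(C)C)cc2)C(=O)C=C(c2ccc(OC(C)(C)C)cc2)C1=O | intermediate
14 | neonambiquinone A, 2,5-bis(4-hydroxyphenyl)-3,6-dioxocyclohexa-1,4-dien-1-yl acetate | CC(=O)OC1=C(c2ccc(O)cc2)C(=O)C=C(c2ccc(O)cc2)C1=O | target

**Step count**
Total steps: 6. Longest linear sequence: 6 steps (1 → 14).

**Steps most likely to fail**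

Step 4. The C3 enolate may be drained through the five-ring aldol at the α-keto ester ketone faster than the adduct reverts, or the open-chain enedione may be consumed by conjugate addition of methoxide, so that acylation at C2 never becomes competitive. The fallback sets out from 8 and comes back at 11; it turns C2 into a better acyl donor, so that every attack at C2 is irreversible and a non-nucleophilic amide base can be used. Saponification of 8 (LiOH, THF/H2O, rt; dilute HCl to pH 3) should give 5-[4-(tert-butoxy)benzyl]-3-[4-(tert-butoxy)phenyl]furan-2-carboxylic acid F1. Steglich esterification (phenol, EDC·HCl, cat. DMAP, CH2Cl2) should give phenyl 5-[4-(tert-butoxy)benzyl]-3-[4-(tert-butoxy)phenyl]furan-2-carboxylate F2. Photooxygenation and Me2S reduction as in step 3 should pass through phenyl 4-[4-(tert-butoxy)benzyl]-6-[4-(tert-butoxy)phenyl]-2,3,7-trioxabicyclo[2.2.1]hept-5-ene-1-carboxylate F3 (not isolated) to phenyl (Z)-3,6-bis[4-(tert-butoxy)phenyl]-2,5-dioxohex-3-enoate F4. NaHMDS (1.05 equiv, THF, −78 → 0 °C) should then close the ring with loss of phenoxide, which deprotonates the trione to the sodium salt 11; the acid work-up of step 4 returns 12.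

Step 3. The cycloaddition of singlet oxygen to the ester-deactivated furan may be slow, the endoperoxide may rearrange before the sulfide reduces it, or the Z-enedione may isomerise or hydrate during handling. The fallback sets out from 8 and comes back at 10; it replaces cycloaddition/reduction by direct oxygen-atom transfer. Dimethyldioxirane (about 1.2 equiv, acetone, −20 → 0 °C) should epoxidise the electron-richer C4=C5 bond remote from the ester to methyl 1-[4-(tert-butoxy)benzyl]-4-[4-(tert-butoxy)phenyl]-2,6-dioxabicyclo[3.1.0]hex-3-ene-3-carboxylate F5 (not isolated). This epoxide should open spontaneously to 10; only acetone is released, so the solution can be concentrated cold and taken straight into step 4.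

Step 1. Electrophilic substitution on the furan deactivated by both ester and bromine may be sluggish, and the chloride may alkylate a second furan to difurylmethanes. The fallback sets out from 1 and comes back at 4; it replaces electrophilic substitution by deprotonation at the most acidic ring position. TMPMgCl·LiCl (1.1 equiv, THF, −40 °C) should give [4-bromo-5-(methoxycarbonyl)furan-2-yl]magnesium chloride F6 (not isolated). Trapping with dry paraformaldehyde (−40 °C → rt; aq. NH4Cl) should give the alcohol 3, isolated in this variant. SOCl2 (CH2Cl2, 0 °C → rt) should convert 3 to 4.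

**Further compounds**
F1 | step 4 | 5-[4-(tert-butoxy)benzyl]-3-[4-(tert-butoxy)phenyl]furan-2-carboxylic acid | OC(=O)c1oc(Cc2ccc(OC(C)(C)C)cc2)cc1-c1ccc(OC(C)(C)C)cc1
F2 | step 4 | phenyl 5-[4-(tert-butoxy)benzyl]-3-[4-(tert-butoxy)phenyl]furan-2-carboxylate | O=C(Oc1ccccc1)c1oc(Cc2ccc(OC(C)(C)C)cc2)cc1-c1ccc(OC(C)(C)C)cc1
F3 | step 4 | phenyl 4-[4-(tert-butoxy)benzyl]-6-[4-(tert-butoxy)phenyl]-2,3,7-trioxabicyclo[2.2.1]hept-5-ene-1-carboxylate (racemic) | O=C(Oc1ccccc1)[C@]12OO[C@](Cc3ccc(OC(C)(C)C)cc3)(O1)C=C2c1ccc(OC(C)(C)C)cc1
F4 | step 4 | phenyl (Z)-3,6-bis[4-(tert-butoxy)phenyl]-2,5-dioxohex-3-enoate | O=C(Oc1ccccc1)C(=O)/C(c1ccc(OC(C)(C)C)cc1)=C\C(=O)Cc1ccc(OC(C)(C)C)cc1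
F5 | step 3 | methyl 1-[4-(tert-butoxy)benzyl]-4-[4-(tert-butoxy)phenyl]-2,6-dioxabicyclo[3.1.0]hex-3-ene-3-carboxylate (racemic) | COC(=O)C1=C(c2ccc(OC(C)(C)C)cc2)[C@@H]3O[C@]3(Cc4ccc(OC(C)(C)C)cc4)O1
F6 | step 1 | [4-bromo-5-(methoxycarbonyl)furan-2-yl]magnesium chloride (LiCl complex) | COC(=O)c1oc([Mg]Cl)cc1Br
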